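Ring C is assembled rather than functionalised. With C1 = C–OH, C2 = C–OAr and C4 = C–alkyl, the bonds C2–C3 and C5–C6 are disconnected. C6–C1–C2 comes from a 4-aryloxyacetoacetate that already carries the ring B ether oxygen. C3–C4–C5 comes from a 2-alkylmalonaldehyde bis(acetal) carrying ring D. Because C4 lies para to C1, this three-carbon electrophile is symmetric. A single Lewis-acid [3+3] cycloaromatisation of the derived 1,3-bis(silyloxy)diene therefore forms both C–C bonds, ring C and the whole carbon framework with no regiochemical choice. The ester left at C6 is then excised and three methyl ethers are cleaved.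

Key step: step 9

Remark (labels): ring A = 3-oxygenated phenyl, ring B = 1,4-phenylene, ring C = the 1,2,4-trisubstituted phenol ring, ring D = 2,5-dioxygenated phenyl. The target has no stereocentre.
Remark (assumption): the double-bond geometries of the silyl enol ether, the diene and the methyl enol ether do not matter, because these carbons all end up in aromatic ring C. Salts formed by simple deprotonation (phenoxide, enolates, phosphonate carbanion, carboxylates) are treated as forms of their numbered parent compound.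

Step 1
Reactants: 1 4-(benzyloxy)benzaldehyde; 2 diethyl (3-methoxybenzyl)phosphonate
Product: 3 (E)-1-(benzyloxy)-4-[2-(3-methoxyphenyl)ethenyl]benzene
Conditions: KOtBu (1.2 equiv), THF, 0 °C → rt
Reagents that add atoms: none
Why: Horner–Wadsworth–Emmons olefination of a non-enolisable aromatic aldehyde with a benzylic phosphonate carbanion should give the (E)-stilbene, whose geometry is erased in step 2 anyway.

Step 2
Reactants: 3 (E)-1-(benzyloxy)-4-[2-(3-methoxyphenyl)ethenyl]benzene
Product: 5 4-[2-(3-methoxyphenyl)ethyl]phenol, via benzyl-protected bibenzyl 4 (not isolated)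
Conditions: H2 (1 atm), 10% Pd/C, EtOAc–MeOH, rt
Reagents that add atoms: none
Why: Heterogeneous catalytic hydrogenation saturates the stilbene C=C to 4 and then hydrogenolyses the benzylic C–O bond in the same flask, while the aryl methyl ether and the arenes are inert at this pressure.

Step 3
Reactants: 5 4-[2-(3-methoxyphenyl)ethyl]phenol; 6 methyl 4-chloroacetoacetate
Product: 7 methyl 4-{4-[2-(3-methoxyphenyl)ethyl]phenoxy}-3-oxobutanoate
Conditions: NaH (2.3 equiv), THF, 0 °C (5 first, then 6 dropwise) → 45 °C; aq. HCl quench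
Reagents that add atoms: none
Why: In this Williamson-type SN2 etherification one equivalent of base forms the phenoxide and the second masks 6 as its enolate against self-condensation, so the phenoxide displaces the primary chloride, a known entry to 4-alkoxy- and 4-aryloxyacetoacetates.

Step 4
Reactants: 7 methyl 4-{4-[2-(3-methoxyphenyl)ethyl]phenoxy}-3-oxobutanoate
Product: 8 methyl (Z)-4-{4-[2-(3-methoxyphenyl)ethyl]phenoxy}-3-(trimethylsilyloxy)but-2-enoate
Conditions: Me3SiCl (1.5 equiv), Et3N (1.6 equiv), toluene, rt, 48–72 h; filtration under argon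
Reagents that add atoms: chlorotrimethylsilane, C[Si](C)(C)Cl
Why: Soft enolisation and O-silylation of the β-keto ester gives the ester-conjugated silyl enol ether, the standard first stage of 1,3-bis(silyl enol ether) synthesis.

Step 5
Reactants: 8 methyl (Z)-4-{4-[2-(3-methoxyphenyl)ethyl]phenoxy}-3-(trimethylsilyloxy)but-2-enoate
Product: 9 1-methoxy-4-{4-[2-(3-methoxyphenyl)ethyl]phenoxy}-1,3-bis(trimethylsilyloxy)buta-1,3-diene (drawn 1Z,3Z; used crude)
Conditions: LiN(iPr)2 (commercial solution, 1.5 equiv), THF, −78 °C; Me3SiCl (1.8 equiv), −78 °C → rt; hexane, filtration under argon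
Reagents that add atoms: chlorotrimethylsilane, C[Si](C)(C)Cl
Why: Kinetic γ-deprotonation of the vinylogous ester at the aryloxy-activated CH2 gives a dienolate that is O-silylated at the ester oxygen, the standard second stage of bis(silyl enol ether) synthesis and one already known for 4-aryloxy cases.

Step 6
Reactants: 10 2-iodo-1,4-dimethoxybenzene; 11 allyl alcohol
Product: 13 3-(2,5-dimethoxyphenyl)propanal, via enol tautomer 12 (not isolated)
Conditions: Pd(OAc)2 (3 mol %), n-Bu4NCl (1 equiv), NaHCO3 (2.5 equiv), DMF, 45 °C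
Reagents that add atoms: none
Why: In this Mizoroki–Heck arylation of allyl alcohol, zerovalent palladium inserts into the C–I bond, the aryl group adds to the terminal alkene carbon, β-hydride elimination towards the carbinol carbon gives enol 12, and tautomerisation gives the saturated aldehyde.

Step 7
Reactants: 13 3-(2,5-dimethoxyphenyl)propanal; 14 (methoxymethyl)triphenylphosphonium chloride
Product: 16 1,4-dimethoxy-2-(4-methoxybut-3-en-1-yl)benzene (E/Z mixture), via methoxymethylidene ylide 15 (not isolated)
Conditions: 14 (1.5 equiv), KOtBu (1.4 equiv), THF, 0 °C; then 13, 0 °C → rt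
Reagents that add atoms: none
Why: Wittig methoxymethylenation with the preformed non-stabilised ylide 15 turns the aldehyde directly into the one-carbon-longer methyl enol ether, and both geometries are equally useful in step 8.

Step 8
Reactants: 16 1,4-dimethoxy-2-(4-methoxybut-3-en-1-yl)benzene; 17 trimethyl orthoformate
Product: 18 2-[2-(2,5-dimethoxyphenyl)ethyl]-1,1,3,3-tetramethoxypropane
Conditions: 17 (5 equiv, neat), BF3·OEt2 (3 mol %), 0 °C → rt; Et3N quench
Reagents that add atoms: none
Why: In this Lewis-acid-catalysed orthoformate–enol ether addition the dimethoxycarbenium ion attacks the nucleophilic β-carbon and methoxide transfer caps the resulting oxocarbenium ion, while the excess of 17, the trace of Lewis acid and the low temperature hold back telomerisation and Friedel–Crafts closure by ring D.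

Step 9
Reactants: 9 1-methoxy-4-{4-[2-(3-methoxyphenyl)ethyl]phenoxy}-1,3-bis(trimethylsilyloxy)buta-1,3-diene; 18 2-[2-(2,5-dimethoxyphenyl)ethyl]-1,1,3,3-tetramethoxypropane
Product: 21 methyl 5-[2-(2,5-dimethoxyphenyl)ethyl]-2-hydroxy-3-{4-[2-(3-methoxyphenyl)ethyl]phenoxy}benzoate, via open-chain aldol adduct 19 (not isolated), via dimethoxycyclohexanone ester 20 (not isolated)
Conditions: 9 (1.5 equiv), TMSOTf (0.3 equiv), CH2Cl2 (ca. 0.5 M), −78 °C → 20 °C, overnight; then 10% aq. HCl
Reagents that add atoms: none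
Why: TMSOTf ionises one acetal of 18 to an oxocarbenium ion that is captured at the aryloxy-bearing terminus C4 of 9 in a vinylogous Mukaiyama aldol step, silyl transfer to the departing methoxide regenerating the catalyst and giving 19. Ionisation of the second acetal lets the β-silyloxyacrylate carbon C2 close ring C in a 6-(enolendo)-exo-trig Mukaiyama aldol (the C=O+ bond stays outside the forming ring) to give 20, and two acid-promoted β-eliminations of methanol followed by dienone–phenol tautomerisation aromatise the ring. The closest known reaction type is the formal [3+3] cyclocondensation of 1,3-bis(silyl enol ethers) with 1,1,3,3-tetraalkoxypropanes, which is established separately for 4-aryloxy dienes and for 2-alkyl tetraalkoxypropanes. No stereocentre is set, since every sp3 centre of 19 and 20 is erased on aromatisation. Regiochemistry needs no control, because 18 is symmetric about its alkyl-bearing carbon and attack through C4 first or C2 first leads to the same 2-hydroxy-3-aryloxy-5-alkyl pattern. The selectivity needed is carbon attack by the diene in preference to six-membered Friedel–Crafts capture of the oxocarbenium ion by ring D and to oligomerisation, and it is secured by the far higher nucleophilicity of the bis(silyl enol ether), its excess, substoichiometric TMSOTf, the low starting temperature and the intramolecular second bond formation.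

Step 10
Reactants: 21 methyl 5-[2-(2,5-dimethoxyphenyl)ethyl]-2-hydroxy-3-{4-[2-(3-methoxyphenyl)ethyl]phenoxy}benzoate
Product: 22 5-[2-(2,5-dimethoxyphenyl)ethyl]-2-hydroxy-3-{4-[2-(3-methoxyphenyl)ethyl]phenoxy}benzoic acid
Conditions: KOH (6 equiv), MeOH–THF–H2O, reflux; then aq. HCl to pH 2
Reagents that add atoms: potassium hydroxide (hydroxide oxygen), [K+].[OH-]
Why: Saponification (acyl-oxygen cleavage by hydroxide) of the hydrogen-bonded salicylate needs excess base and heat, which the methyl ethers, the diaryl ether and the bibenzyl chains tolerate.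

Step 11
Reactants: 22 5-[2-(2,5-dimethoxyphenyl)ethyl]-2-hydroxy-3-{4-[2-(3-methoxyphenyl)ethyl]phenoxy}benzoic acid
Product: 23 4-[2-(2,5-dimethoxyphenyl)ethyl]-2-{4-[2-(3-methoxyphenyl)ethyl]phenoxy}phenol
Conditions: Cu2O (10 mol %), 1,10-phenanthroline (20 mol %), NMP–quinoline (3:1), 180 °C, argon
Reagents that add atoms: none
Why: In this copper-catalysed protodecarboxylation the monovalent copper carboxylate extrudes CO2 to an aryl–copper species that is protonated, supported by the thermal ipso-protonation path typical of salicylic acids; copper is chosen over a monovalent silver salt, which could oxidise the free electron-rich phenol, and the hydroquinone is still masked at this stage.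

Step 12
Reactants: 23 4-[2-(2,5-dimethoxyphenyl)ethyl]-2-{4-[2-(3-methoxyphenyl)ethyl]phenoxy}phenol
Product: 24 2-[2-(4-hydroxy-3-{4-[2-(3-hydroxyphenyl)ethyl]phenoxy}phenyl)ethyl]benzene-1,4-diol (CNP0300581.0)
Conditions: BBr3 (8 equiv), CH2Cl2, −78 °C → rt; ice-water quench and extraction under argon
Reagents that add atoms: none
Why: In this Lewis-acid aryl methyl ether cleavage BBr3 binds each methoxy oxygen and bromide removes the methyl group by SN2, the diaryl ether offers no sp3 C–O bond to attack, and hydrolysis of the aryl borates releases the tetraphenol.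

Compound list
1 | 4-(benzyloxy)benzaldehyde | O=Cc1ccc(OCc2ccccc2)cc1 | starting material
2 | diethyl (3-methoxybenzyl)phosphonate | CCOP(=O)(Cc1cccc(OC)c1)OCC | starting material
3 | (E)-1-(benzyloxy)-4-[2-(3-methoxyphenyl)ethenyl]benzene | COc1cccc(/C=C/c2ccc(OCc3ccccc3)cc2)c1 | intermediate
4 | 1-(benzyloxy)-4-[2-(3-methoxyphenyl)ethyl]benzene | COc1cccc(CCc2ccc(OCc3ccccc3)cc2)c1 | intermediate
5 | 4-[2-(3-methoxyphenyl)ethyl]phenol | COc1cccc(CCc2ccc(O)cc2)c1 | intermediate
6 | methyl 4-chloroacetoacetate (methyl 4-chloro-3-oxobutanoate) | COC(=O)CC(=O)CCl | starting material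
7 | methyl 4-{4-[2-(3-methoxyphenyl)ethyl]phenoxy}-3-oxobutanoate | COC(=O)CC(=O)COc1ccc(CCc2cccc(OC)c2)cc1 | intermediate
8 | methyl (Z)-4-{4-[2-(3-methoxyphenyl)ethyl]phenoxy}-3-(trimethylsilyloxy)but-2-enoate | COC(=O)/C=C(/COc1ccc(CCc2cccc(OC)c2)cc1)O[Si](C)(C)C | intermediate
9 | 1-methoxy-4-{4-[2-(3-methoxyphenyl)ethyl]phenoxy}-1,3-bis(trimethylsilyloxy)buta-1,3-diene (drawn 1Z,3Z) | CO/C(O[Si](C)(C)C)=C/C(O[Si](C)(C)C)=C/Oc1ccc(CCc2cccc(OC)c2)cc1 | intermediate
10 | 2-iodo-1,4-dimethoxybenzene | COc1ccc(OC)c(I)c1 | starting material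
11 | allyl alcohol (prop-2-en-1-ol) | C=CCO | starting material
12 | 3-(2,5-dimethoxyphenyl)prop-1-en-1-ol (enol, geometry undefined) | COc1ccc(OC)c(CC=CO)c1 | intermediate
13 | 3-(2,5-dimethoxyphenyl)propanal | COc1ccc(OC)c(CCC=O)c1 | intermediate
14 | (methoxymethyl)triphenylphosphonium chloride | COC[P+](c1ccccc1)(c1ccccc1)c1ccccc1.[Cl-] | starting material
15 | (methoxymethylidene)triphenylphosphorane | COC=P(c1ccccc1)(c1ccccc1)c1ccccc1 | intermediate
16 | 1,4-dimethoxy-2-(4-methoxybut-3-en-1-yl)benzene (E/Z mixture) | COC=CCCc1cc(OC)ccc1OC | intermediate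
17 | trimethyl orthoformate | COC(OC)OC | starting material
18 | 2-[2-(2,5-dimethoxyphenyl)ethyl]-1,1,3,3-tetramethoxypropane | COC(OC)C(CCc1cc(OC)ccc1OC)C(OC)OC | intermediate
19 | methyl 6-(dimethoxymethyl)-8-(2,5-dimethoxyphenyl)-5-methoxy-4-{4-[2-(3-methoxyphenyl)ethyl]phenoxy}-3-(trimethylsilyloxy)oct-2-enoate (diastereomer mixture) | COC(=O)C=C(O[Si](C)(C)C)C(Oc1ccc(CCc2cccc(OC)c2)cc1)C(OC)C(CCc1cc(OC)ccc1OC)C(OC)OC | intermediate
20 | methyl 5-[2-(2,5-dimethoxyphenyl)ethyl]-4,6-dimethoxy-3-{4-[2-(3-methoxyphenyl)ethyl]phenoxy}-2-oxocyclohexane-1-carboxylate (diastereomer mixture) | COC(=O)C1C(OC)C(CCc2cc(OC)ccc2OC)C(OC)C(Oc2ccc(CCc3cccc(OC)c3)cc2)C1=O | intermediate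
21 | methyl 5-[2-(2,5-dimethoxyphenyl)ethyl]-2-hydroxy-3-{4-[2-(3-methoxyphenyl)ethyl]phenoxy}benzoate | COC(=O)c1cc(CCc2cc(OC)ccc2OC)cc(Oc2ccc(CCc3cccc(OC)c3)cc2)c1O | intermediate
22 | 5-[2-(2,5-dimethoxyphenyl)ethyl]-2-hydroxy-3-{4-[2-(3-methoxyphenyl)ethyl]phenoxy}benzoic acid | O=C(O)c1cc(CCc2cc(OC)ccc2OC)cc(Oc2ccc(CCc3cccc(OC)c3)cc2)c1O | intermediate
23 | 4-[2-(2,5-dimethoxyphenyl)ethyl]-2-{4-[2-(3-methoxyphenyl)ethyl]phenoxy}phenol | COc1cccc(CCc2ccc(Oc3cc(CCc4cc(OC)ccc4OC)ccc3O)cc2)c1 | intermediate
24 | 2-[2-(4-hydroxy-3-{4-[2-(3-hydroxyphenyl)ethyl]phenoxy}phenyl)ethyl]benzene-1,4-diol | Oc1cccc(CCc2ccc(Oc3cc(CCc4cc(O)ccc4O)ccc3O)cc2)c1 | target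

Total step count: 12.
Longest linear sequence: 9 (steps 1–5, then 9–12). The ring D branch (steps 6–8) joins at step 9.

Steps most likely to fail

1. Step 9.
- What may go wrong: bond formation between the hindered aryloxy-bearing diene terminus and the branched oxocarbenium ion may be slow. Protodesilylation of the diene by liberated methanol, Friedel–Crafts closure by ring D or oligomerisation could then take over.
- Fallback: it sets out from 5 and rejoins at 23, and it buys ring C instead of building it.
- Ullmann ether coupling of 5 with commercial 4-(benzyloxy)-3-bromobenzaldehyde (CuI, N,N-dimethylglycine, Cs2CO3, dioxane, 100 °C) should give 4-(benzyloxy)-3-{4-[2-(3-methoxyphenyl)ethyl]phenoxy}benzaldehyde F1.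
- A Michaelis–Arbuzov reaction of commercial 2,5-dimethoxybenzyl chloride with P(OEt)3 (neat, 140 °C) supplies diethyl (2,5-dimethoxybenzyl)phosphonate F2.
- Horner–Wadsworth–Emmons olefination of F1 with F2 (KOtBu, THF) should give (E)-1-(benzyloxy)-4-[2-(2,5-dimethoxyphenyl)ethenyl]-2-{4-[2-(3-methoxyphenyl)ethyl]phenoxy}benzene F3.
- Hydrogenation of F3 over Pd/C saturates the alkene and removes the benzyl group in one flask to deliver 23.

2. Step 11.
- What may go wrong: loss of CO2 may be slow or incomplete, because the ipso carbon is activated by only one ortho oxygen. Prolonged heating could then erode the material.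
- Fallback: it sets out from 21 and rejoins at 24. The phenol is capped first, so the acid becomes an ortho-alkoxybenzoic acid. That is the class for which silver-catalysed protodecarboxylation is best established, and no oxidisable free phenol is present.
- MeI and K2CO3 in acetone should give methyl 5-[2-(2,5-dimethoxyphenyl)ethyl]-2-methoxy-3-{4-[2-(3-methoxyphenyl)ethyl]phenoxy}benzoate F4.
- KOH saponification gives 5-[2-(2,5-dimethoxyphenyl)ethyl]-2-methoxy-3-{4-[2-(3-methoxyphenyl)ethyl]phenoxy}benzoic acid F5.
- Ag2CO3 (10 mol %) with AcOH (5 mol %) in DMSO at 120 °C should give 4-[2-(2,5-dimethoxyphenyl)ethyl]-1-methoxy-2-{4-[2-(3-methoxyphenyl)ethyl]phenoxy}benzene F6.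
- BBr3, used as in step 12 but now cleaving four methyl ethers, gives 24.

3. Step 3.
- What may go wrong: displacement of chloride from the enolate form of the chloroketoester may be slow. Self-condensation of that enolate and C-alkylation could then compete.
- Fallback: it sets out from 5 and rejoins at 7, and it assembles the four-carbon unit from two two-carbon units without any chloroketone.
- Alkylation of 5 with methyl bromoacetate (K2CO3, acetone, reflux) should give methyl {4-[2-(3-methoxyphenyl)ethyl]phenoxy}acetate F7.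
- LiOH in THF–H2O gives {4-[2-(3-methoxyphenyl)ethyl]phenoxy}acetic acid F8.
- 1,1'-Carbonyldiimidazole in THF converts F8 into 1-({4-[2-(3-methoxyphenyl)ethyl]phenoxy}acetyl)imidazole F9.
- A decarboxylative Claisen condensation of F9 with KO2CCH2CO2Me, MgCl2 and Et3N in MeCN, followed by acidic work-up, delivers 7.

Further compounds
F1 | step 9 | 4-(benzyloxy)-3-{4-[2-(3-methoxyphenyl)ethyl]phenoxy}benzaldehyde | COc1cccc(CCc2ccc(Oc3cc(C=O)ccc3OCc3ccccc3)cc2)c1
F2 | step 9 | diethyl (2,5-dimethoxybenzyl)phosphonate | CCOP(=O)(Cc1cc(OC)ccc1OC)OCC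
F3 | step 9 | (E)-1-(benzyloxy)-4-[2-(2,5-dimethoxyphenyl)ethenyl]-2-{4-[2-(3-methoxyphenyl)ethyl]phenoxy}benzene | COc1cccc(CCc2ccc(Oc3cc(/C=C/c4cc(OC)ccc4OC)ccc3OCc3ccccc3)cc2)c1
F4 | step 11 | methyl 5-[2-(2,5-dimethoxyphenyl)ethyl]-2-methoxy-3-{4-[2-(3-methoxyphenyl)ethyl]phenoxy}benzoate | COC(=O)c1cc(CCc2cc(OC)ccc2OC)cc(Oc2ccc(CCc3cccc(OC)c3)cc2)c1OC
F5 | step 11 | 5-[2-(2,5-dimethoxyphenyl)ethyl]-2-methoxy-3-{4-[2-(3-methoxyphenyl)ethyl]phenoxy}benzoic acid | O=C(O)c1cc(CCc2cc(OC)ccc2OC)cc(Oc2ccc(CCc3cccc(OC)c3)cc2)c1OC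
F6 | step 11 | 4-[2-(2,5-dimethoxyphenyl)ethyl]-1-methoxy-2-{4-[2-(3-methoxyphenyl)ethyl]phenoxy}benzene | COc1cccc(CCc2ccc(Oc3cc(CCc4cc(OC)ccc4OC)ccc3OC)cc2)c1
F7 | step 3 | methyl {4-[2-(3-methoxyphenyl)ethyl]phenoxy}acetate | COC(=O)COc1ccc(CCc2cccc(OC)c2)cc1
F8 | step 3 | {4-[2-(3-methoxyphenyl)ethyl]phenoxy}acetic acid | O=C(O)COc1ccc(CCc2cccc(OC)c2)cc1
F9 | step 3 | 1-({4-[2-(3-methoxyphenyl)ethyl]phenoxy}acetyl)imidazole | O=C(COc1ccc(CCc2cccc(OC)c2)cc1)n1ccnc1
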